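1. Retrosynthesis (benzo[7]annulene locants C-1 to C-9a): the two angelates come off last. The 2-en-3-one of ring B is traced back to a C-1 ketone with a C-3 silyloxy group (transposition by elimination), and one C-9 methyl to a conjugate addition, which exposes a C-9=C-9a enone.
2. Ring A is then a cyclohepta-1,4-diene: C-5=C-6 and C-9=C-9a flank C-4a, and the oxygenated C-7–C-8 bond lies opposite. This is the retron of a cis-divinylcyclopropane rearrangement, so cutting C-7–C-8 (Cope) and C-4a–C-9a (carbenoid addition to a C-4a=C-5 alkene) opens both rings to an acyclic vinyl diazo ketone.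
3. Forward: the chain is joined linearly (alkyne carboalumination/oxirane opening, syn aldol, Weinreb ketone synthesis, diazo transfer, vinylation). One rhodium-catalysed operation then closes ring B (six-membered) by cyclopropanation and ring A (seven-membered) by Cope rearrangement.
4. Then: methyl conjugate addition (quaternary C-9, C-9a–H), reduction and mesylation at C-1, oxidation at C-3 with E1cB elimination to the enone, desilylation, double angeloylation.
5. Stereochemistry: C-2/C-3 come from an auxiliary-controlled syn aldol, steer the cyclopropanation face (C-4a) and are erased later. C-7 and C-8 follow stereospecifically from the (E)- and (Z)-enol ether geometries in the boat Cope transition state. C-9a comes from kinetic protonation on the face of H-4a.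

Key step: step 14

Assumption: β denotes the face of the bicycle that carries H-4a; the carbinol centre formed at C-1 in step 16 is carried as both epimers (undefined in the SMILES of 26–29) because it becomes sp2 in step 19.

**Step 1**
Reactants: 1 tert-butyl(but-3-yn-1-yloxy)dimethylsilane
Product: 4 (E)-6-[(tert-butyldimethylsilyl)oxy]-4-methylhex-3-en-1-ol, via alkenyldimethylalane 2 (not isolated), via lithium alkenylalanate 3 (not isolated)
Conditions: Me3Al, Cp2ZrCl2 (cat.), CH2Cl2, 0 °C → rt; n-BuLi, THF, −78 °C; oxirane, −78 → 0 °C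
Reagents that add atoms: trimethylaluminium C[Al](C)C; oxirane C1CO1
Why: Zirconium-catalysed syn-carboalumination places methyl on the internal alkyne carbon, and the derived alanate opens oxirane with retention, so the trisubstituted alkene should form as the E isomer.

**Step 2**
Reactants: 4 (E)-6-[(tert-butyldimethylsilyl)oxy]-4-methylhex-3-en-1-ol
Product: 5 (E)-6-[(tert-butyldimethylsilyl)oxy]-4-methylhex-3-enal
Conditions: Dess–Martin periodinane, NaHCO3, CH2Cl2, 0 °C
Reagents that add atoms: none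
Why: Buffered Dess–Martin oxidation should give the β,γ-unsaturated aldehyde without migration of the double bond into conjugation.

**Step 3**
Reactants: 5 (E)-6-[(tert-butyldimethylsilyl)oxy]-4-methylhex-3-enal; 6 (R)-4-benzyl-3-propanoyl-1,3-oxazolidin-2-one
Product: 8 (R)-4-benzyl-3-[(2R,3S,5E)-8-[(tert-butyldimethylsilyl)oxy]-3-hydroxy-2,6-dimethyloct-5-enoyl]-1,3-oxazolidin-2-one, via dibutylboron (Z)-enolate 7 (not isolated)
Conditions: 6, Bu2BOTf, i-Pr2NEt, CH2Cl2, −78 → 0 °C; then 5, −78 → 0 °C; pH 7 buffer, MeOH, H2O2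
Reagents that add atoms: none
Why: Evans syn-aldol reaction, in which the (Z)-boron enolate reacts through a closed chair transition state with one enolate face shielded by the (R)-benzyl auxiliary, sets the 2R,3S pair.

**Step 4**
Reactants: 8 aldol adduct
Product: 9 (2R,3S,5E)-8-[(tert-butyldimethylsilyl)oxy]-3-hydroxy-N-methoxy-N,2,6-trimethyloct-5-enamide
Conditions: MeONHMe·HCl, Me3Al, CH2Cl2, −20 → 0 °C
Reagents that add atoms: N,O-dimethylhydroxylamine hydrochloride CNOC.Cl
Why: Aluminium-amide transamination to the Weinreb amide is assisted by the free β-hydroxyl and should release the auxiliary without epimerisation at C-2.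

**Step 5**
Reactants: 9 hydroxy Weinreb amide
Product: 10 (2R,3S,5E)-3,8-bis[(tert-butyldimethylsilyl)oxy]-N-methoxy-N,2,6-trimethyloct-5-enamide
Conditions: TBSOTf, 2,6-lutidine, CH2Cl2, −78 → 0 °C
Reagents that add atoms: tert-butyldimethylsilyl trifluoromethanesulfonate CC(C)(C)[Si](C)(C)OS(=O)(=O)C(F)(F)F
Why: Silylation masks the secondary hydroxyl, which would otherwise undergo O–H insertion with the later carbenoid.

**Step 6**
Reactants: 10 bis-silyl ether
Product: 11 (2R,3S,5E)-3-[(tert-butyldimethylsilyl)oxy]-8-hydroxy-N-methoxy-N,2,6-trimethyloct-5-enamide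
Conditions: HF·pyridine, pyridine, THF, 0 °C
Reagents that add atoms: none
Why: The unhindered primary silyl ether is cleaved much faster than the secondary one flanked by the C-2 methyl group.

**Step 7**
Reactants: 11 primary alcohol
Product: 12 (2R,3S,5E)-3-[(tert-butyldimethylsilyl)oxy]-N-methoxy-N,2,6-trimethyl-8-oxooct-5-enamide
Conditions: Dess–Martin periodinane, NaHCO3, CH2Cl2, 0 °C
Reagents that add atoms: none
Why: Neutral Dess–Martin oxidation should deliver the isomerisation-prone β,γ-unsaturated aldehyde, which is used at once.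

**Step 8**
Reactants: 12 aldehyde
Product: 13 (2R,3S,5E,7E)-3-[(tert-butyldimethylsilyl)oxy]-N-methoxy-N,2,6-trimethyl-8-[(triisopropylsilyl)oxy]octa-5,7-dienamide
Conditions: TIPSOTf, Et3N, CH2Cl2, −78 → 0 °C
Reagents that add atoms: triisopropylsilyl trifluoromethanesulfonate CC(C)[Si](C(C)C)(C(C)C)OS(=O)(=O)C(F)(F)F
Why: Soft enolisation can only remove the doubly activated hydrogen α to the aldehyde, so the conjugated silyl dienol ether forms regiospecifically with the existing E alkene retained and the new enol ether expected mainly E, while the Weinreb amide is not enolised.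

**Step 9**
Reactants: 13 dienol ether Weinreb amide
Product: 14 (3R,4S,6E,8E)-4-[(tert-butyldimethylsilyl)oxy]-3,7-dimethyl-9-[(triisopropylsilyl)oxy]nona-6,8-dien-2-one
Conditions: MeMgBr, THF, −20 → 0 °C
Reagents that add atoms: methylmagnesium bromide C[Mg]Br
Why: Weinreb ketone synthesis, in which the stable magnesium chelate prevents over-addition and the silyl dienol ether is inert to the Grignard reagent.

**Step 10**
Reactants: 14 methyl ketone
Product: 16 (3R,4S,6E,8E)-4-[(tert-butyldimethylsilyl)oxy]-1-diazo-3,7-dimethyl-9-[(triisopropylsilyl)oxy]nona-6,8-dien-2-one, via trifluoroacetyl diketone 15 (not isolated)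
Conditions: LiN(SiMe3)2, THF, −78 °C; CF3CO2CH2CF3; then MsN3, Et3N, H2O, MeCN, rt
Reagents that add atoms: methanesulfonyl azide CS(=O)(=O)N=[N+]=[N-]
Why: Deacylative (Regitz-type) diazo transfer, in which the kinetic methyl enolate is trifluoroacetylated and the activated diketone accepts the diazo group with loss of the trifluoroacetyl unit.

**Step 11**
Reactants: 17 2-bromopropanal
Product: 18 (Z)-[(2-bromoprop-1-en-1-yl)oxy]triisopropylsilane
Conditions: TIPSOTf, Et3N, CH2Cl2, −78 → 0 °C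
Reagents that add atoms: triisopropylsilyl trifluoromethanesulfonate CC(C)[Si](C(C)C)(C(C)C)OS(=O)(=O)C(F)(F)F
Why: Enol silylation of the α-bromo aldehyde is expected to favour the Z isomer (bromine and oxygen syn, the usual cis preference of vicinal heteroatom-substituted alkenes), and any E isomer would be removed by chromatography.

**Step 12**
Reactants: 18 (Z)-bromo enol ether
Product: 20 (Z)-[(2-iodoprop-1-en-1-yl)oxy]triisopropylsilane, via vinyllithium 19 (not isolated)
Conditions: t-BuLi (2 equiv), Et2O, −78 °C; I2, −78 °C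
Reagents that add atoms: iodine II
Why: Bromine–lithium exchange and iodination both proceed with retention of alkene configuration at low temperature, so iodine ends cis to the silyloxy group as bromine was.

**Step 13**
Reactants: 16 diazo ketone; 20 (Z)-iodo enol ether
Product: 21 (1Z,5R,6S,8E,10E)-6-[(tert-butyldimethylsilyl)oxy]-3-diazo-2,5,9-trimethyl-1,11-bis[(triisopropylsilyl)oxy]undeca-1,8,10-trien-4-one
Conditions: Pd(PPh3)4 (5 mol %), Et3N, Bu4NBr, MeCN, rt, dark
Reagents that add atoms: none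
Why: Palladium-catalysed cross-coupling of the diazo C–H bond of an acyl diazomethane with a vinyl iodide keeps the diazo group and the alkene geometry, placing the siloxy group cis to the diazo carbon.

**Step 14**
Reactants: 21 vinyl diazo ketone
Product: 23 (2R,3S)-3α-[(tert-butyldimethylsilyl)oxy]-2β,5,9-trimethyl-7α,8β-bis[(triisopropylsilyl)oxy]-2,3,4,4a,7,8-hexahydro-1H-benzo[7]annulen-1-one (4a-H β), via cis-divinylcyclopropane 22 (not isolated)
Conditions: Rh2(OAc)4 (1 mol %), CH2Cl2, slow addition of 21, 0 °C → rt; then PhMe, 90 °C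
Reagents that add atoms: none
Why: Loss of N2 gives an electrophilic rhodium vinylcarbenoid that adds stereospecifically to the nucleophilic terminal C-4a=C-5 alkene of the siloxydiene to give cis-divinylcyclopropane 22, whose strain then drives a [3,3] (Cope) shift through the boat transition state, breaking the transient C-5–C-9a bond and forming C-7–C-8, so that C-4a–C-9a and C-7–C-8 are made in one operation. The closest known reaction type is the tandem cyclopropanation/Cope rearrangement of vinyl diazo carbonyl compounds with dienes (a formal (4+3) cycloaddition), including its intramolecular form. Ring B closes in the cyclopropanation (6-exo attack of the carbenoid carbon on the tethered alkene), and ring A closes in the sigmatropic step as a four-atom ring expansion of the three-membered ring. C-4a is set by a chair-like transition state with the 2-methyl and 3-silyloxy groups both equatorial and the alkene placed to avoid allylic strain, which puts H-4a syn to H-3. C-7 and C-8 follow stereospecifically from the enol ether geometries: the E (outward) siloxy group ends cis to C-4 and the Z (inward) siloxy group trans to it, giving the 7α,8β-trans pattern. The step needs chemoselectivity for the C-4a=C-5 alkene over the enol ether alkene, C–H insertion and ylide formation, which the six-membered tether, the polarisation of the dienol ether toward C-4a and the bulky, weakly basic silyl ether should secure, and it needs the cis-divinyl arrangement, which the E geometry of C-4a=C-5 and the tether guarantee.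

**Step 15**
Reactants: 23 bicyclic dienone
Product: 25 (2R,3S)-3α-[(tert-butyldimethylsilyl)oxy]-2β,5,9,9-tetramethyl-7α,8β-bis[(triisopropylsilyl)oxy]-2,3,4,4a,7,8,9,9a-octahydro-1H-benzo[7]annulen-1-one (cis-fused; 4a-H β; 9a-H β), via bromomagnesium enolate 24 (not isolated)
Conditions: MeMgBr, CuBr·SMe2 (cat.), THF/Me2S, −40 → −10 °C; then AcOH in THF, −78 °C
Reagents that add atoms: methylmagnesium bromide C[Mg]Br
Why: Copper-catalysed conjugate addition of methyl to the s-cis exocyclic enone (as in pulegone) makes the quaternary C-9, and kinetic protonation of the enolate on the face syn to the angular H-4a should give the cis ring fusion.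

**Step 16**
Reactants: 25 ketone
Product: 26 3α-[(tert-butyldimethylsilyl)oxy]-2β,5,9,9-tetramethyl-7α,8β-bis[(triisopropylsilyl)oxy]-2,3,4,4a,7,8,9,9a-octahydro-1H-benzo[7]annulen-1-ol (cis-fused; C-1 epimers)
Conditions: LiAlH4, Et2O, −78 °C
Reagents that add atoms: none
Why: Fast hydride reduction at low temperature removes the ketone before C-9a can epimerise, and either C-1 epimer serves because C-1 becomes sp2 in step 19.

**Step 17**
Reactants: 26 alcohol
Product: 27 1-methanesulfonate of 26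
Conditions: MsCl, Et3N, DMAP (cat.), CH2Cl2, 0 °C
Reagents that add atoms: methanesulfonyl chloride CS(=O)(=O)Cl
Why: Sulfonylation turns the C-1 oxygen into the leaving group for the later β-elimination.

**Step 18**
Reactants: 27 mesylate
Product: 28 3α-hydroxy-2β,5,9,9-tetramethyl-7α,8β-bis[(triisopropylsilyl)oxy]-2,3,4,4a,7,8,9,9a-octahydro-1H-benzo[7]annulen-1-yl methanesulfonate
Conditions: HF·pyridine, pyridine, THF, 0 °C → rt
Reagents that add atoms: none
Why: The tert-butyldimethylsilyl ether is cleaved faster than the two triisopropylsilyl ethers, which are more hindered at silicon.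

**Step 19**
Reactants: 28 hydroxy mesylate
Product: 30 (4aR,7R,8R,9aS)-2,5,9,9-tetramethyl-7,8-bis[(triisopropylsilyl)oxy]-4,4a,7,8,9,9a-hexahydro-3H-benzo[7]annulen-3-one, via 3-oxo mesylate 29 (not isolated)
Conditions: Dess–Martin periodinane, NaHCO3, CH2Cl2, 0 °C → rt; then Et3N, rt
Reagents that add atoms: none
Why: Oxidation gives a β-mesyloxy ketone that undergoes E1cB elimination through the C-2 enolate, which places the double bond regiospecifically at C-1=C-2 and erases the auxiliary centres at C-1, C-2 and C-3.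

**Step 20**
Reactants: 30 bis-silyl enone
Product: 31 (4aR,7R,8R,9aS)-7,8-dihydroxy-2,5,9,9-tetramethyl-4,4a,7,8,9,9a-hexahydro-3H-benzo[7]annulen-3-one
Conditions: Bu4NF, AcOH, THF, 0 °C → rt
Reagents that add atoms: none
Why: Fluoride desilylation buffered with acetic acid frees both hydroxyls while avoiding γ-deprotonation of the enone at C-9a.

**Step 21**
Reactants: 31 diol; 32 angelic acid [(Z)-2-methylbut-2-enoic acid]
Product: 35 (4aR,7R,8R,9aS)-2,5,9,9-tetramethyl-3-oxo-4,4a,7,8,9,9a-hexahydro-3H-benzo[7]annulene-7,8-diyl bis[(Z)-2-methylbut-2-enoate], via mixed anhydride 33 (not isolated), via 7-monoangelate 34 (not isolated)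
Conditions: 32 (3 equiv), 2,4,6-trichlorobenzoyl chloride (3 equiv), Et3N, PhMe, rt; then 31, PhMe, 80 °C (no DMAP)
Reagents that add atoms: (Z)-2-methylbut-2-enoic acid (angelic acid, the second equivalent of 32 built into the product) C/C=C(/C)C(=O)O
Why: Yamaguchi-type esterification in which two equivalents of the hindered mixed anhydride each transfer only the angeloyl group, first to the allylic C-7 hydroxyl (giving 34) and then on heating to the hindered C-8 hydroxyl, while omitting nucleophilic catalysts should limit Z → E isomerisation to the tiglate.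

**Compound list**

1 | tert-butyl(but-3-yn-1-yloxy)dimethylsilane | C#CCCO[Si](C)(C)C(C)(C)C | starting material
2 | (E)-{4-[(tert-butyldimethylsilyl)oxy]-2-methylbut-1-en-1-yl}dimethylaluminium | C[Al](C)/C=C(\C)CCO[Si](C)(C)C(C)(C)C | intermediate
3 | lithium butyl{(E)-4-[(tert-butyldimethylsilyl)oxy]-2-methylbut-1-en-1-yl}dimethylaluminate | [Li+].CCCC[Al-](C)(C)/C=C(\C)CCO[Si](C)(C)C(C)(C)C | intermediate
4 | (E)-6-[(tert-butyldimethylsilyl)oxy]-4-methylhex-3-en-1-ol | OCC/C=C(\C)CCO[Si](C)(C)C(C)(C)C | intermediate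
5 | (E)-6-[(tert-butyldimethylsilyl)oxy]-4-methylhex-3-enal | O=CC/C=C(\C)CCO[Si](C)(C)C(C)(C)C | intermediate
6 | (R)-4-benzyl-3-propanoyl-1,3-oxazolidin-2-one | CCC(=O)N1[C@H](Cc2ccccc2)COC1=O | starting material
7 | dibutylboron (Z)-enolate of 6 | CCCCB(CCCC)O/C(=C\C)N1[C@H](Cc2ccccc2)COC1=O | intermediate
8 | (R)-4-benzyl-3-[(2R,3S,5E)-8-[(tert-butyldimethylsilyl)oxy]-3-hydroxy-2,6-dimethyloct-5-enoyl]-1,3-oxazolidin-2-one | O=C(N1[C@H](Cc2ccccc2)COC1=O)[C@H](C)[C@@H](O)C/C=C(\C)CCO[Si](C)(C)C(C)(C)C | intermediate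
9 | (2R,3S,5E)-8-[(tert-butyldimethylsilyl)oxy]-3-hydroxy-N-methoxy-N,2,6-trimethyloct-5-enamide | CON(C)C(=O)[C@H](C)[C@@H](O)C/C=C(\C)CCO[Si](C)(C)C(C)(C)C | intermediate
10 | (2R,3S,5E)-3,8-bis[(tert-butyldimethylsilyl)oxy]-N-methoxy-N,2,6-trimethyloct-5-enamide | CON(C)C(=O)[C@H](C)[C@@H](O[Si](C)(C)C(C)(C)C)C/C=C(\C)CCO[Si](C)(C)C(C)(C)C | intermediate
11 | (2R,3S,5E)-3-[(tert-butyldimethylsilyl)oxy]-8-hydroxy-N-methoxy-N,2,6-trimethyloct-5-enamide | CON(C)C(=O)[C@H](C)[C@@H](O[Si](C)(C)C(C)(C)C)C/C=C(\C)CCO | intermediate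
12 | (2R,3S,5E)-3-[(tert-butyldimethylsilyl)oxy]-N-methoxy-N,2,6-trimethyl-8-oxooct-5-enamide | CON(C)C(=O)[C@H](C)[C@@H](O[Si](C)(C)C(C)(C)C)C/C=C(\C)CC=O | intermediate
13 | (2R,3S,5E,7E)-3-[(tert-butyldimethylsilyl)oxy]-N-methoxy-N,2,6-trimethyl-8-[(triisopropylsilyl)oxy]octa-5,7-dienamide | CON(C)C(=O)[C@H](C)[C@@H](O[Si](C)(C)C(C)(C)C)C/C=C(C)/C=C/O[Si](C(C)C)(C(C)C)C(C)C | intermediate
14 | (3R,4S,6E,8E)-4-[(tert-butyldimethylsilyl)oxy]-3,7-dimethyl-9-[(triisopropylsilyl)oxy]nona-6,8-dien-2-one | CC(=O)[C@H](C)[C@@H](O[Si](C)(C)C(C)(C)C)C/C=C(C)/C=C/O[Si](C(C)C)(C(C)C)C(C)C | intermediate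
15 | (5R,6S,8E,10E)-6-[(tert-butyldimethylsilyl)oxy]-1,1,1-trifluoro-5,9-dimethyl-11-[(triisopropylsilyl)oxy]undeca-8,10-diene-2,4-dione | O=C(CC(=O)[C@H](C)[C@@H](O[Si](C)(C)C(C)(C)C)C/C=C(C)/C=C/O[Si](C(C)C)(C(C)C)C(C)C)C(F)(F)F | intermediate
16 | (3R,4S,6E,8E)-4-[(tert-butyldimethylsilyl)oxy]-1-diazo-3,7-dimethyl-9-[(triisopropylsilyl)oxy]nona-6,8-dien-2-one | [N-]=[N+]=CC(=O)[C@H](C)[C@@H](O[Si](C)(C)C(C)(C)C)C/C=C(C)/C=C/O[Si](C(C)C)(C(C)C)C(C)C | intermediate
17 | 2-bromopropanal | CC(Br)C=O | starting material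
18 | (Z)-[(2-bromoprop-1-en-1-yl)oxy]triisopropylsilane | C/C(Br)=C/O[Si](C(C)C)(C(C)C)C(C)C | intermediate
19 | (E)-{1-[(triisopropylsilyl)oxy]prop-1-en-2-yl}lithium (lithium cis to the silyloxy group, in the place of bromine in 18) | [Li]/C(C)=C\O[Si](C(C)C)(C(C)C)C(C)C | intermediate
20 | (Z)-[(2-iodoprop-1-en-1-yl)oxy]triisopropylsilane | C/C(I)=C/O[Si](C(C)C)(C(C)C)C(C)C | intermediate
21 | (1Z,5R,6S,8E,10E)-6-[(tert-butyldimethylsilyl)oxy]-3-diazo-2,5,9-trimethyl-1,11-bis[(triisopropylsilyl)oxy]undeca-1,8,10-trien-4-one | [N-]=[N+]=C(/C(C)=C\O[Si](C(C)C)(C(C)C)C(C)C)C(=O)[C@H](C)[C@@H](O[Si](C)(C)C(C)(C)C)C/C=C(C)/C=C/O[Si](C(C)C)(C(C)C)C(C)C | intermediate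
22 | 4-[(tert-butyldimethylsilyl)oxy]-3,7-dimethyl-1-{(Z)-1-[(triisopropylsilyl)oxy]prop-1-en-2-yl}-7-{(E)-2-[(triisopropylsilyl)oxy]ethenyl}bicyclo[4.1.0]heptan-2-one (the two alkenyl groups cis on the three-membered ring, anti to the six-membered ring) | O=C1[C@H](C)[C@@H](O[Si](C)(C)C(C)(C)C)C[C@H]2[C@](C)(/C=C/O[Si](C(C)C)(C(C)C)C(C)C)[C@@]12/C(C)=C\O[Si](C(C)C)(C(C)C)C(C)C | intermediate
23 | (2R,3S)-3α-[(tert-butyldimethylsilyl)oxy]-2β,5,9-trimethyl-7α,8β-bis[(triisopropylsilyl)oxy]-2,3,4,4a,7,8-hexahydro-1H-benzo[7]annulen-1-one (4a-H β) | CC(C)[Si](C(C)C)(C(C)C)O[C@@H]1C=C(C)[C@@H]2C[C@H](O[Si](C)(C)C(C)(C)C)[C@@H](C)C(=O)C2=C(C)[C@H]1O[Si](C(C)C)(C(C)C)C(C)C | intermediate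
24 | bromomagnesium C-1 enolate of 25 | CC(C)[Si](C(C)C)(C(C)C)O[C@@H]1C=C(C)[C@@H]2C[C@H](O[Si](C)(C)C(C)(C)C)[C@@H](C)C(O[Mg]Br)=C2C(C)(C)[C@H]1O[Si](C(C)C)(C(C)C)C(C)C | intermediate
25 | (2R,3S)-3α-[(tert-butyldimethylsilyl)oxy]-2β,5,9,9-tetramethyl-7α,8β-bis[(triisopropylsilyl)oxy]-2,3,4,4a,7,8,9,9a-octahydro-1H-benzo[7]annulen-1-one (cis-fused) | CC(C)[Si](C(C)C)(C(C)C)O[C@@H]1C=C(C)[C@@H]2C[C@H](O[Si](C)(C)C(C)(C)C)[C@@H](C)C(=O)[C@@H]2C(C)(C)[C@H]1O[Si](C(C)C)(C(C)C)C(C)C | intermediate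
26 | 3α-[(tert-butyldimethylsilyl)oxy]-2β,5,9,9-tetramethyl-7α,8β-bis[(triisopropylsilyl)oxy]-2,3,4,4a,7,8,9,9a-octahydro-1H-benzo[7]annulen-1-ol (cis-fused; C-1 epimers) | CC(C)[Si](C(C)C)(C(C)C)O[C@@H]1C=C(C)[C@@H]2C[C@H](O[Si](C)(C)C(C)(C)C)[C@@H](C)C(O)[C@@H]2C(C)(C)[C@H]1O[Si](C(C)C)(C(C)C)C(C)C | intermediate
27 | 1-methanesulfonate of 26 (C-1 epimers) | CC(C)[Si](C(C)C)(C(C)C)O[C@@H]1C=C(C)[C@@H]2C[C@H](O[Si](C)(C)C(C)(C)C)[C@@H](C)C(OS(C)(=O)=O)[C@@H]2C(C)(C)[C@H]1O[Si](C(C)C)(C(C)C)C(C)C | intermediate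
28 | 3α-hydroxy-2β,5,9,9-tetramethyl-7α,8β-bis[(triisopropylsilyl)oxy]-2,3,4,4a,7,8,9,9a-octahydro-1H-benzo[7]annulen-1-yl methanesulfonate (C-1 epimers) | CC(C)[Si](C(C)C)(C(C)C)O[C@@H]1C=C(C)[C@@H]2C[C@H](O)[C@@H](C)C(OS(C)(=O)=O)[C@@H]2C(C)(C)[C@H]1O[Si](C(C)C)(C(C)C)C(C)C | intermediate
29 | 2β,5,9,9-tetramethyl-3-oxo-7α,8β-bis[(triisopropylsilyl)oxy]-2,3,4,4a,7,8,9,9a-octahydro-1H-benzo[7]annulen-1-yl methanesulfonate (C-1 epimers) | CC(C)[Si](C(C)C)(C(C)C)O[C@@H]1C=C(C)[C@@H]2CC(=O)[C@@H](C)C(OS(C)(=O)=O)[C@@H]2C(C)(C)[C@H]1O[Si](C(C)C)(C(C)C)C(C)C | intermediate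
30 | (4aR,7R,8R,9aS)-2,5,9,9-tetramethyl-7,8-bis[(triisopropylsilyl)oxy]-4,4a,7,8,9,9a-hexahydro-3H-benzo[7]annulen-3-one | CC(C)[Si](C(C)C)(C(C)C)O[C@@H]1C=C(C)[C@@H]2CC(=O)C(C)=C[C@@H]2C(C)(C)[C@H]1O[Si](C(C)C)(C(C)C)C(C)C | intermediate
31 | (4aR,7R,8R,9aS)-7,8-dihydroxy-2,5,9,9-tetramethyl-4,4a,7,8,9,9a-hexahydro-3H-benzo[7]annulen-3-one | O[C@@H]1C=C(C)[C@@H]2CC(=O)C(C)=C[C@@H]2C(C)(C)[C@H]1O | intermediate
32 | angelic acid [(Z)-2-methylbut-2-enoic acid] | C/C=C(/C)C(=O)O | starting material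
33 | (Z)-2-methylbut-2-enoic 2,4,6-trichlorobenzoic anhydride | C/C=C(/C)C(=O)OC(=O)c1c(Cl)cc(Cl)cc1Cl | intermediate
34 | (4aR,7R,8R,9aS)-8-hydroxy-2,5,9,9-tetramethyl-3-oxo-4,4a,7,8,9,9a-hexahydro-3H-benzo[7]annulen-7-yl (Z)-2-methylbut-2-enoate | C/C=C(/C)C(=O)O[C@@H]1C=C(C)[C@@H]2CC(=O)C(C)=C[C@@H]2C(C)(C)[C@H]1O | intermediate
35 | (4aR,7R,8R,9aS)-2,5,9,9-tetramethyl-3-oxo-4,4a,7,8,9,9a-hexahydro-3H-benzo[7]annulene-7,8-diyl bis[(Z)-2-methylbut-2-enoate] | C/C=C(/C)C(=O)O[C@@H]1C=C(C)[C@@H]2CC(=O)C(C)=C[C@@H]2C(C)(C)[C@H]1OC(=O)/C(C)=C\C | target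

**Totals**

Total step count: 21 (19 in the main line, 2 for iodide 20).
Longest linear sequence: 19 steps (steps 1–10 and 13–21).

**Steps most likely to fail**

Step 14. The inward-pointing (Z)-siloxy group has to pass H-4a in the boat transition state, so the Cope step may be slow enough for the diazo compound or the cyclopropane to be lost to pyrazole formation or silyl migration. The Z geometry may also erode before the rearrangement. In the fallback the C-8 oxygen is introduced after ring construction, which also avoids the vinylation of step 13. Setting out from Weinreb amide 13, addition of (2-methylallyl)magnesium chloride (THF, −20 °C) should give β,γ-unsaturated ketone (5R,6S,8E,10E)-6-[(tert-butyldimethylsilyl)oxy]-2,5,9-trimethyl-11-[(triisopropylsilyl)oxy]undeca-1,8,10-trien-4-one F1. Diazo transfer with 4-acetamidobenzenesulfonyl azide and DBU should give the isopropenyl diazo ketone F2. Rh2(OAc)4 should then trigger the same cascade, now without an inward substituent, through the cis-divinylcyclopropane F3 (not isolated) to the 8-unsubstituted dienone F4. Soft enolisation (TIPSOTf, Et3N) toward C-8 should give the extended silyl dienol ether F5. Vinylogous Rubottom oxidation with dimethyldioxirane should deliver oxygen anti to the 7α-siloxy group, giving the γ-hydroxy enone F6. Silylation (TIPSOTf, 2,6-lutidine) returns to the route at 23.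

Step 15. The tetrasubstituted, doubly flanked enone may resist conjugate addition, and the neighbouring 8β-siloxy group may divert protonation of the enolate to the other face, giving the trans-fused epimer. The fallback builds the second methyl from a cyclopropane. Setting out from 23, Luche reduction (NaBH4, CeCl3, MeOH) should give the allylic alcohol F7. Hydroxyl-directed Simmons–Smith cyclopropanation (Et2Zn, CH2I2) of the C-9=C-9a alkene should give the cyclopropyl carbinol F8. Dess–Martin oxidation should give the cyclopropyl ketone F9. Reductive opening with SmI2 (HMPA, t-BuOH, THF) is expected to cleave the exocyclic C-9a–CH2 bond, the cyclopropane bond that can align with the carbonyl π system while ring A stays intact, unveiling the second C-9 methyl; protonation of the enolate returns to the route at 25.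

Step 21. Acylation of the neopentyl-like C-8 hydroxyl may be so slow that the angeloyl donor isomerises to the tigloyl isomer, or the reaction may stop at the C-7 monoester. The fallback builds the Z alkenes on the ester instead. Setting out from diol 31, esterification with 2-[bis(2,2,2-trifluoroethoxy)phosphoryl]propanoic acid (DCC, DMAP) should give the bis(phosphonopropanoate) F10. Double Still–Gennari olefination with acetaldehyde (KN(SiMe3)2, 18-crown-6, THF, −78 °C) should form both (Z)-2-methylbut-2-enoates and return to the route at 35.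

**Further compounds**

F1 | step 14 | (5R,6S,8E,10E)-6-[(tert-butyldimethylsilyl)oxy]-2,5,9-trimethyl-11-[(triisopropylsilyl)oxy]undeca-1,8,10-trien-4-one | C=C(C)CC(=O)[C@H](C)[C@@H](O[Si](C)(C)C(C)(C)C)C/C=C(C)/C=C/O[Si](C(C)C)(C(C)C)C(C)C
F2 | step 14 | (5R,6S,8E,10E)-6-[(tert-butyldimethylsilyl)oxy]-3-diazo-2,5,9-trimethyl-11-[(triisopropylsilyl)oxy]undeca-1,8,10-trien-4-one | C=C(C)C(=[N+]=[N-])C(=O)[C@H](C)[C@@H](O[Si](C)(C)C(C)(C)C)C/C=C(C)/C=C/O[Si](C(C)C)(C(C)C)C(C)C
F3 | step 14 | 4-[(tert-butyldimethylsilyl)oxy]-3,7-dimethyl-1-(prop-1-en-2-yl)-7-{(E)-2-[(triisopropylsilyl)oxy]ethenyl}bicyclo[4.1.0]heptan-2-one (alkenyl groups cis) | O=C1[C@H](C)[C@@H](O[Si](C)(C)C(C)(C)C)C[C@H]2[C@](C)(/C=C/O[Si](C(C)C)(C(C)C)C(C)C)[C@@]12C(C)=C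
F4 | step 14 | (2R,3S)-3α-[(tert-butyldimethylsilyl)oxy]-2β,5,9-trimethyl-7α-[(triisopropylsilyl)oxy]-2,3,4,4a,7,8-hexahydro-1H-benzo[7]annulen-1-one | CC(C)[Si](C(C)C)(C(C)C)O[C@@H]1C=C(C)[C@@H]2C[C@H](O[Si](C)(C)C(C)(C)C)[C@@H](C)C(=O)C2=C(C)C1
F5 | step 14 | 3α-[(tert-butyldimethylsilyl)oxy]-2β,5,9-trimethyl-1,7α-bis[(triisopropylsilyl)oxy]-3,4,4a,7-tetrahydro-2H-benzo[7]annulene | CC(C)[Si](C(C)C)(C(C)C)O[C@@H]1C=C(C)[C@@H]2C[C@H](O[Si](C)(C)C(C)(C)C)[C@@H](C)C(O[Si](C(C)C)(C(C)C)C(C)C)=C2C(C)=C1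
F6 | step 14 | (2R,3S)-3α-[(tert-butyldimethylsilyl)oxy]-8β-hydroxy-2β,5,9-trimethyl-7α-[(triisopropylsilyl)oxy]-2,3,4,4a,7,8-hexahydro-1H-benzo[7]annulen-1-one | CC(C)[Si](C(C)C)(C(C)C)O[C@@H]1C=C(C)[C@@H]2C[C@H](O[Si](C)(C)C(C)(C)C)[C@@H](C)C(=O)C2=C(C)[C@H]1O
F7 | step 15 | 3α-[(tert-butyldimethylsilyl)oxy]-2β,5,9-trimethyl-7α,8β-bis[(triisopropylsilyl)oxy]-2,3,4,4a,7,8-hexahydro-1H-benzo[7]annulen-1-ol (C-1 epimers) | CC(C)[Si](C(C)C)(C(C)C)O[C@@H]1C=C(C)[C@@H]2C[C@H](O[Si](C)(C)C(C)(C)C)[C@@H](C)C(O)C2=C(C)[C@H]1O[Si](C(C)C)(C(C)C)C(C)C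
F8 | step 15 | 9,9a-methano adduct of F7 (cyclopropane across C-9 and C-9a, syn to the C-1 hydroxyl) | CC(C)[Si](C(C)C)(C(C)C)O[C@@H]1C=C(C)[C@@H]2C[C@H](O[Si](C)(C)C(C)(C)C)[C@@H](C)C(O)C23CC3(C)[C@H]1O[Si](C(C)C)(C(C)C)C(C)C
F9 | step 15 | 9,9a-methano ketone from F8 (C-1 ketone) | CC(C)[Si](C(C)C)(C(C)C)O[C@@H]1C=C(C)[C@@H]2C[C@H](O[Si](C)(C)C(C)(C)C)[C@@H](C)C(=O)C23CC3(C)[C@H]1O[Si](C(C)C)(C(C)C)C(C)C
F10 | step 21 | (4aR,7R,8R,9aS)-2,5,9,9-tetramethyl-3-oxo-4,4a,7,8,9,9a-hexahydro-3H-benzo[7]annulene-7,8-diyl bis{2-[bis(2,2,2-trifluoroethoxy)phosphoryl]propanoate} | CC(C(=O)O[C@@H]1C=C(C)[C@@H]2CC(=O)C(C)=C[C@@H]2C(C)(C)[C@H]1OC(=O)C(C)P(=O)(OCC(F)(F)F)OCC(F)(F)F)P(=O)(OCC(F)(F)F)OCC(F)(F)F
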